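**Retrosynthetic overview**
1. Labels: ring C1 (C=O), C2 (C–N), C3 (=CH), C4 (quaternary C–OH), C5 (CH–OH), C6 (CH2); side chain C1'–C9'. Last disconnection, after removing a cyclohexylidene ketal and a tert-butyl ester: the C2–N enamide bond (copper-catalysed vinylic amidation of a ring iodoenone with the side-chain primary enamide).
2. Ring fragment: 2-iodoenone ⇐ enone (α-iodination) ⇐ achiral p-quinol by an organocatalytic desymmetrizing ketalization/oxa-Michael cascade (C5–O bond; C4 and C5 set together) ⇐ para-alkylphenol (oxidative dearomatization, C4–O bond).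
3. Side chain: C2'=C3' by Wittig olefination of an α-methyl aldehyde; C7'–C8' by copper-catalysed alkyl–alkyl coupling; both methyl stereocentres by organocatalytic methanolysis of meso-2,4-dimethylglutaric anhydride.
4. Ring order: ring A (the carbocycle) is the benzene ring of the starting phenol; ring B (dioxolane, spiro-linked to ring C from cyclohexanone) is closed in the desymmetrization and opened again in the last step.

Assumption: 1, 7, 11 and 13 are taken as commercial, and the sense of induction of (DHQD)2AQN is taken as drawn; if it is opposite, (DHQ)2AQN is used instead and nothing else changes.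

Catalyst names: TRIP = 3,3'-bis(2,4,6-triisopropylphenyl)-1,1'-binaphthyl-2,2'-diyl hydrogen phosphate; (DHQD)2AQN = hydroquinidine anthraquinone-1,4-diyl diether.

Step 1
Reactants: 1 5-(4-hydroxyphenyl)pentanoic acid
Product: 2 tert-butyl 5-(4-hydroxyphenyl)pentanoate
Conditions: Cl3CC(=NH)Ot-Bu (2 equiv), CH2Cl2/cyclohexane 1:1, rt
Reagents that add atoms: tert-butyl 2,2,2-trichloroacetimidate, CC(C)(C)OC(=N)C(Cl)(Cl)Cl
Why: Imidate esterification: the carboxylic acid protonates the trichloroacetimidate and is tert-butylated, while the much less acidic phenol stays free because no Lewis acid is added.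

Step 2
Reactants: 2 tert-butyl 5-(4-hydroxyphenyl)pentanoate
Product: 3 tert-butyl 5-(1-hydroxy-4-oxocyclohexa-2,5-dien-1-yl)pentanoate
Conditions: PhI(OAc)2 (1.2 equiv), MeCN/H2O 3:1, 0 °C
Reagents that add atoms: water, O
Why: Oxidative dearomatization of a para-alkylphenol by trivalent iodine, with water captured at the para carbon, gives the achiral mirror-symmetric p-quinol and leaves the ester untouched.

Step 3
Reactants: 3 tert-butyl 5-(1-hydroxy-4-oxocyclohexa-2,5-dien-1-yl)pentanoate
Product: 5 tert-butyl 5-[(3aR,7aS)-6-oxo-3a,6,7,7a-tetrahydrospiro[1,3-benzodioxole-2,1'-cyclohexan]-3a-yl]pentanoate, via cyclohexanone hemiketal 4 (not isolated)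
Conditions: cyclohexanone (10 equiv), TRIP (10 mol%, enantiomer chosen for 3aR,7aS), toluene, 35 °C
Reagents that add atoms: cyclohexanone, O=C1CCCCC1
Why: Proposed new method: a chiral phosphoric acid-catalysed desymmetrizing ketalization/oxa-Michael cascade in which a ketone instead of an aldehyde supplies the tether; the acid catalyses reversible addition of the tertiary OH of 3 to cyclohexanone (hemiketal 4), then holds the hemiketal OH on its P=O oxygen and the dienone carbonyl on its P–OH so that the hemiketal oxygen adds 5-exo to one of the two enantiotopic enone β-carbons; the tether allows only cis ring fusion, so the catalyst's choice of enone arm fixes C4 (R) and C5 (S) together as the cis-diol ketal; cyclohexanone is chosen because its carbonyl-addition equilibria are roughly ten times more favourable than those of acetone and its ketal carbon is not a stereocentre; the closest known reaction type is the Brønsted acid-catalysed acetalization/oxa-Michael desymmetrization of p-quinols with aldehydes.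

Step 4
Reactants: 5 tert-butyl 5-[(3aR,7aS)-6-oxo-3a,6,7,7a-tetrahydrospiro[1,3-benzodioxole-2,1'-cyclohexan]-3a-yl]pentanoate
Product: 6 tert-butyl 5-[(3aR,7aS)-5-iodo-6-oxo-3a,6,7,7a-tetrahydrospiro[1,3-benzodioxole-2,1'-cyclohexan]-3a-yl]pentanoate
Conditions: I2 (2 equiv), pyridine/CH2Cl2 1:1, 0 °C → rt
Reagents that add atoms: iodine, II
Why: Baylis–Hillman-type α-iodination of an enone (pyridine adds at C3, the enolate is iodinated at C2, pyridine is eliminated), which works on 4,4-disubstituted cyclohexenones and whose basic medium spares the ketal, the ester and both stereocentres.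

Step 5
Reactants: 7 (3R,5S)-3,5-dimethyloxane-2,6-dione (meso-2,4-dimethylglutaric anhydride)
Product: 8 (2R,4S)-5-methoxy-2,4-dimethyl-5-oxopentanoic acid
Conditions: MeOH (10 equiv), (DHQD)2AQN (15 mol%), Et2O, −40 °C
Reagents that add atoms: methanol, CO
Why: Organocatalytic alcoholytic desymmetrization of a meso anhydride: the bis-cinchona alkaloid acts as a chiral general base and delivers methanol to one of the two enantiotopic carbonyl groups, which fixes both methyl-bearing centres (2R,4S) at once.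

Step 6
Reactants: 8 (2R,4S)-5-methoxy-2,4-dimethyl-5-oxopentanoic acid
Product: 9 methyl (2S,4R)-5-hydroxy-2,4-dimethylpentanoate
Conditions: BH3·SMe2 (1.2 equiv), THF, −10 °C → rt; aqueous work-up
Reagents that add atoms: none
Why: Chemoselective borane reduction of a carboxylic acid (via the acyloxyborane) beside a methyl ester; no stereocentre is touched, and the product is used at once to avoid lactonization.

Step 7
Reactants: 9 methyl (2S,4R)-5-hydroxy-2,4-dimethylpentanoate
Product: 10 methyl (2S,4R)-5-bromo-2,4-dimethylpentanoate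
Conditions: CBr4 (1.3 equiv), PPh3 (1.4 equiv), CH2Cl2, 0 °C
Reagents that add atoms: carbon tetrabromide, BrC(Br)(Br)Br
Why: Appel bromination of a primary alcohol (SN2 on the alkoxyphosphonium ion) under neutral conditions that neither lactonize nor epimerize.

Step 8
Reactants: 10 methyl (2S,4R)-5-bromo-2,4-dimethylpentanoate; 11 isopropylmagnesium chloride
Product: 12 methyl (2S,4S)-2,4,6-trimethylheptanoate
Conditions: Li2CuCl4 (3 mol%), NMP (4 equiv), THF, 0 °C → rt, slow addition of 11 (1.5 equiv)
Reagents that add atoms: none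
Why: Kochi-type copper-catalysed alkyl–alkyl cross-coupling of a Grignard reagent with a primary bromide, where NMP makes coupling faster than attack on the α-branched ester; neither stereocentre is involved.

Step 9
Reactants: 12 methyl (2S,4S)-2,4,6-trimethylheptanoate; 13 2-(triphenyl-λ5-phosphanylidene)acetamide
Product: 15 (2E,4S,6S)-4,6,8-trimethylnon-2-enamide, via (2S,4S)-2,4,6-trimethylheptanal 14 (not isolated)
Conditions: i-Bu2AlH (1.05 equiv), CH2Cl2, −78 °C; MeOH quench; then 13 (1.5 equiv), −78 °C → rt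
Reagents that add atoms: none
Why: Partial ester reduction through the aluminium hemiacetal followed by in-flask Wittig olefination with a stabilized, weakly basic ylide gives the E-enamide without isolating or epimerizing the α-methyl aldehyde.

Step 10
Reactants: 6 tert-butyl 5-[(3aR,7aS)-5-iodo-6-oxo-3a,6,7,7a-tetrahydrospiro[1,3-benzodioxole-2,1'-cyclohexan]-3a-yl]pentanoate; 15 (2E,4S,6S)-4,6,8-trimethylnon-2-enamide
Product: 16 tert-butyl 5-[(3aR,7aS)-6-oxo-5-{[(2E,4S,6S)-4,6,8-trimethylnon-2-enoyl]amino}-3a,6,7,7a-tetrahydrospiro[1,3-benzodioxole-2,1'-cyclohexan]-3a-yl]pentanoate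
Conditions: CuI (10 mol%), MeNHCH2CH2NHMe (20 mol%), K2CO3 (2 equiv), toluene, 70 °C
Reagents that add atoms: none
Why: Goldberg-type copper-catalysed amidation of a vinyl iodide with a primary amide forms the C2–N bond; the weak heterogeneous base limits β-alkoxide elimination and no stereocentre is affected.

Step 11
Reactants: 16 tert-butyl 5-[(3aR,7aS)-6-oxo-5-{[(2E,4S,6S)-4,6,8-trimethylnon-2-enoyl]amino}-3a,6,7,7a-tetrahydrospiro[1,3-benzodioxole-2,1'-cyclohexan]-3a-yl]pentanoate
Product: 17 5-[(1R,6S)-1,6-dihydroxy-4-oxo-3-{[(2E,4S,6S)-4,6,8-trimethylnon-2-enoyl]amino}cyclohex-2-en-1-yl]pentanoic acid (Salternamide E)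
Conditions: TFA/H2O 9:1, 0 °C, 1 h
Reagents that add atoms: none
Why: Acidolysis in one operation: aqueous trifluoroacetic acid hydrolyses the cyclohexylidene ketal and cleaves the tert-butyl ester by the E1 path, while the 2-amidoenone is a deactivated enamide and the cold, short exposure limits dehydration.

**Compound list**
1 | 5-(4-hydroxyphenyl)pentanoic acid | OC(=O)CCCCc1ccc(O)cc1 | starting material
2 | tert-butyl 5-(4-hydroxyphenyl)pentanoate | CC(C)(C)OC(=O)CCCCc1ccc(O)cc1 | intermediate
3 | tert-butyl 5-(1-hydroxy-4-oxocyclohexa-2,5-dien-1-yl)pentanoate (achiral p-quinol) | CC(C)(C)OC(=O)CCCCC1(O)C=CC(=O)C=C1 | intermediate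
4 | tert-butyl 5-{1-[(1-hydroxycyclohexyl)oxy]-4-oxocyclohexa-2,5-dien-1-yl}pentanoate (cyclohexanone hemiketal of 3, not isolated) | CC(C)(C)OC(=O)CCCCC1(OC2(O)CCCCC2)C=CC(=O)C=C1 | intermediate
5 | tert-butyl 5-[(3aR,7aS)-6-oxo-3a,6,7,7a-tetrahydrospiro[1,3-benzodioxole-2,1'-cyclohexan]-3a-yl]pentanoate (cis-fused cyclohexylidene ketal of the C4,C5-diol enone) | O=C1C=C[C@@]2(CCCCC(=O)OC(C)(C)C)OC3(CCCCC3)O[C@H]2C1 | intermediate
6 | tert-butyl 5-[(3aR,7aS)-5-iodo-6-oxo-3a,6,7,7a-tetrahydrospiro[1,3-benzodioxole-2,1'-cyclohexan]-3a-yl]pentanoate | O=C1C(I)=C[C@@]2(CCCCC(=O)OC(C)(C)C)OC3(CCCCC3)O[C@H]2C1 | intermediate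
7 | (3R,5S)-3,5-dimethyloxane-2,6-dione (meso, cis) | O1C(=O)[C@H](C)C[C@H](C)C1=O | starting material
8 | (2R,4S)-5-methoxy-2,4-dimethyl-5-oxopentanoic acid | OC(=O)[C@H](C)C[C@H](C)C(=O)OC | intermediate
9 | methyl (2S,4R)-5-hydroxy-2,4-dimethylpentanoate | OC[C@H](C)C[C@H](C)C(=O)OC | intermediate
10 | methyl (2S,4R)-5-bromo-2,4-dimethylpentanoate | BrC[C@H](C)C[C@H](C)C(=O)OC | intermediate
11 | isopropylmagnesium chloride | CC(C)[Mg]Cl | starting material
12 | methyl (2S,4S)-2,4,6-trimethylheptanoate | CC(C)C[C@H](C)C[C@H](C)C(=O)OC | intermediate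
13 | 2-(triphenyl-λ5-phosphanylidene)acetamide | NC(=O)C=P(c1ccccc1)(c1ccccc1)c1ccccc1 | starting material
14 | (2S,4S)-2,4,6-trimethylheptanal (not isolated) | CC(C)C[C@H](C)C[C@H](C)C=O | intermediate
15 | (2E,4S,6S)-4,6,8-trimethylnon-2-enamide | CC(C)C[C@H](C)C[C@H](C)/C=C/C(N)=O | intermediate
16 | tert-butyl 5-[(3aR,7aS)-6-oxo-5-{[(2E,4S,6S)-4,6,8-trimethylnon-2-enoyl]amino}-3a,6,7,7a-tetrahydrospiro[1,3-benzodioxole-2,1'-cyclohexan]-3a-yl]pentanoate | CC(C)C[C@H](C)C[C@H](C)/C=C/C(=O)NC1=C[C@@]2(CCCCC(=O)OC(C)(C)C)OC3(CCCCC3)O[C@H]2CC1=O | intermediate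
17 | 5-[(1R,6S)-1,6-dihydroxy-4-oxo-3-{[(2E,4S,6S)-4,6,8-trimethylnon-2-enoyl]amino}cyclohex-2-en-1-yl]pentanoic acid (Salternamide E) | CC(C)C[C@H](C)C[C@H](C)/C=C/C(=O)NC1=C[C@](O)(CCCCC(=O)O)[C@@H](O)CC1=O | target

**Step count and risks**
Total steps: 11 (ring branch steps 1–4, side-chain branch steps 5–9, union and unmasking steps 10–11). Longest linear sequence: 7 steps (7 → 17 through steps 5–11).

Step 3 (the proposed new cascade). The hemiketal of a tertiary alcohol with a ketone is sparsely populated and its cyclization is crowded. The ketal enone could also revert by retro-oxa-Michael reaction and lose enantiopurity. The fallback uses known chemistry, sets out from 3 and comes back at 5. Treat 3 with 2-methylpropanal (3 equiv) and TRIP (5 mol%, enantiomer that delivers the 3aR,7aS acetal) in toluene at rt, the established aldehyde acetalization/oxa-Michael desymmetrization. This gives tert-butyl 5-[(3aR,7aS)-6-oxo-2-(propan-2-yl)-3a,6,7,7a-tetrahydro-1,3-benzodioxol-3a-yl]pentanoate F1 (acetal carbon as formed, left undefined). Hydrolyse the acetal at this robust stage (AcOH/H2O 4:1, 60 °C) to tert-butyl 5-[(1R,6S)-1,6-dihydroxy-4-oxocyclohex-2-en-1-yl]pentanoate F2. Ketalize F2 with 1,1-dimethoxycyclohexane (PPTS, CH2Cl2, rt) to reach 5.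

Step 10 (C–N coupling). The iodoenone is hindered at C3 and carries a β-alkoxy ketone, so base and heat may open ring B by E1cB elimination or cause deiodination. The fallback sets out from 6 and comes back at 16. Remove the ketone first by Luche reduction (NaBH4, CeCl3·7H2O, MeOH, −40 °C) to give tert-butyl 5-[(3aR,7aS)-6-hydroxy-5-iodo-3a,6,7,7a-tetrahydrospiro[1,3-benzodioxole-2,1'-cyclohexan]-3a-yl]pentanoate F3 (either carbinol epimer), which cannot eliminate. Couple F3 with 15 as an ordinary vinyl iodide (CuI, MeNHCH2CH2NHMe, Cs2CO3, THF, 60 °C) to give tert-butyl 5-[(3aR,7aS)-6-hydroxy-5-{[(2E,4S,6S)-4,6,8-trimethylnon-2-enoyl]amino}-3a,6,7,7a-tetrahydrospiro[1,3-benzodioxole-2,1'-cyclohexan]-3a-yl]pentanoate F4. Reoxidize the allylic alcohol with Dess–Martin periodinane (NaHCO3, CH2Cl2, 0 °C) to reach 16.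

Step 11 (global acidolysis). Strong acid could ionize the tertiary allylic alcohol or dehydrate the β-hydroxy ketone, which leads toward an aromatic aminophenol. The fallback sets out from 16 and comes back at 17. Remove only the ketal with AcOH/H2O 4:1 at rt to give tert-butyl 5-[(1R,6S)-1,6-dihydroxy-4-oxo-3-{[(2E,4S,6S)-4,6,8-trimethylnon-2-enoyl]amino}cyclohex-2-en-1-yl]pentanoate F5. Then hydrolyse the tert-butyl ester at pH 7 with an esterase that accepts tert-butyl esters (Bacillus subtilis esterase or Candida antarctica lipase A, phosphate buffer with MeCN cosolvent, 30 °C), so that no strong acid is used.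

**Further compounds**
F1 | step 3 | tert-butyl 5-[(3aR,7aS)-6-oxo-2-(propan-2-yl)-3a,6,7,7a-tetrahydro-1,3-benzodioxol-3a-yl]pentanoate | O=C1C=C[C@@]2(CCCCC(=O)OC(C)(C)C)OC(C(C)C)O[C@H]2C1
F2 | step 3 | tert-butyl 5-[(1R,6S)-1,6-dihydroxy-4-oxocyclohex-2-en-1-yl]pentanoate | O=C1C=C[C@](O)(CCCCC(=O)OC(C)(C)C)[C@@H](O)C1
F3 | step 10 | tert-butyl 5-[(3aR,7aS)-6-hydroxy-5-iodo-3a,6,7,7a-tetrahydrospiro[1,3-benzodioxole-2,1'-cyclohexan]-3a-yl]pentanoate | OC1C(I)=C[C@@]2(CCCCC(=O)OC(C)(C)C)OC3(CCCCC3)O[C@H]2C1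
F4 | step 10 | tert-butyl 5-[(3aR,7aS)-6-hydroxy-5-{[(2E,4S,6S)-4,6,8-trimethylnon-2-enoyl]amino}-3a,6,7,7a-tetrahydrospiro[1,3-benzodioxole-2,1'-cyclohexan]-3a-yl]pentanoate | CC(C)C[C@H](C)C[C@H](C)/C=C/C(=O)NC1=C[C@@]2(CCCCC(=O)OC(C)(C)C)OC3(CCCCC3)O[C@H]2CC1O
F5 | step 11 | tert-butyl 5-[(1R,6S)-1,6-dihydroxy-4-oxo-3-{[(2E,4S,6S)-4,6,8-trimethylnon-2-enoyl]amino}cyclohex-2-en-1-yl]pentanoate | CC(C)C[C@H](C)C[C@H](C)/C=C/C(=O)NC1=C[C@](O)(CCCCC(=O)OC(C)(C)C)[C@@H](O)CC1=O
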